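**Vessel and question.** The closed, stirred vessel holds free monomer, initiator and radical scavenger at one temperature, and in each earlier run the first reading of monomer in chains is zero.

all flasks: initiator 2 mol%
- east: free monomer 20 mM; radical scavenger 0.018 mol%; temperature −15 °C; run made earlier
- north: free monomer 20 mM; radical scavenger 0.072 mol%; temperature 12 °C; run made earlier
- south: free monomer 10 mM; radical scavenger 0.036 mol%; temperature −15 °C; run made earlier
- beta: free monomer 20 mM; radical scavenger 0.036 mol%; temperature 20 °C; time 8.0 h
- epsilon: free monomer 20 mM; radical scavenger 0.036 mol%; temperature 35 °C; time 8.0 h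
- alpha: free monomer 20 mM; radical scavenger 0.036 mol%; temperature 5 °C; time 8.0 h
- eta: free monomer 20 mM; radical scavenger 0.036 mol%; temperature −10 °C; time 8.0 h

| run | time / h | monomer in chains / % | free monomer / % |
|---|---|---|---|
| east | 5.00 | 0 | 99.0 |
| east | 12.0 | 0 | 95.9 |
| east | 25.0 | 0 | 94.2 |
| east | 60.0 | 13.6 | 73.5 |
| north | 0.833 | 0 | 95.0 |
| north | 2.00 | 5.2 | 82.4 |
| north | 4.00 | 19.4 | 65.7 |
| north | 10.0 | 40.7 | 35.5 |
| south | 15.0 | 0 | 97.8 |
| south | 30.0 | 0.3 | 97.4 |
| south | 50.0 | 0 | 93.3 |
| south | 60.0 | 2.3 | 88.2 |

(each reading ± 1 percentage point)



1. the flask that comes out highest in amount of monomer in chains, in percent of the free monomer charged, or "all alike" when all lie within 1.5 percentage points (beta / epsilon / alpha / eta / all alike)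
2. monomer in chains at the end, in percent of the free monomer charged, beta
3. monomer in chains at the end, in percent of the free monomer charged, epsilon
4. monomer in chains at the end, in percent of the free monomer charged, alpha
5. monomer in chains at the end, in percent of the free monomer charged, eta

**Scavenger clock.** Take the catching of radicals by the radical scavenger as the fast step: each radical from the initiator then removes one scavenger, each initiator gives two radicals, and the wait, the induction period, ends when the scavenger charge has been met. With k as the decomposition constant of the initiator, a last zero reading gives an upper reading of k, since the wait lasts at least that long.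

**Two ways.** East and south both start at [radical scavenger] = 0.00360 mM, but south has half of east's [initiator]. East still reads zero at 25.0 h, which gives k = 1.80 × 10⁻⁴ h⁻¹. South still reads zero at 50.0 h, which gives 1.80 × 10⁻⁴ h⁻¹. Both values are upper limits set by the sampling times, so their equality is no check of the proportion to [initiator], which stays an assumption of this reckoning: a wait of like length in both runs fits the same zero readings.

**Into temperature.** North at 12 °C reads zero at 0.833 h, which gives 0.0216 h⁻¹, and against south this reads as an activation energy of 109 kJ mol⁻¹, an estimate made from two upper limits.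

**Own reckoning.** Eta comes to 19.1 h, and this is the scavenger clock, the scavenger loading over twice the initiator loading times k at the flask's temperature. It is longer than the run, so eta should show no chains at the end and keep 58.2% of its scavenger. Alpha's clock is 1.32 h and epsilon's is 0.0137 h, both shorter than the run, so chains grow there, and the clock gives no ranking among the flasks that pass it.

**Forecast and result.** The forecast named beta highest, with beta 54%, epsilon 49%, alpha 20% and eta 0%, and of the coldest flask it held that “eta gives nothing in 8 h”. The simulation puts epsilon highest, with beta 56.3%, epsilon 65.7%, alpha 21.3% and eta 0.0270%.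

    initiator → 2 initiating radical (k = 0.00710 min⁻¹, Ea = 103 kJ mol⁻¹)
    free monomer + initiating radical → growing radical + monomer in chains (k = 2.00 × 10⁵ M⁻¹ s⁻¹, Ea = 21.0 kJ mol⁻¹)
    free monomer + growing radical → monomer in chains + growing radical, rate k3*[growing radical]*[free monomer] (k = 24000 M⁻¹ s⁻¹, Ea = 17.0 kJ mol⁻¹)
    2 growing radical → dead chain (k = 8.80 × 10⁸ M⁻¹ s⁻¹, Ea = 9.00 kJ mol⁻¹)
    2 free monomer → self-condensation product (k = 0.230 M⁻¹ min⁻¹, Ea = 71.0 kJ mol⁻¹)
    growing radical + radical scavenger → ended chains (k = 7.40 × 10⁷ M⁻¹ s⁻¹, Ea = 14.0 kJ mol⁻¹)
    (constants at 35 °C)

**Eta's wait.** At 8.00 h eta keeps 60.9% of its radical scavenger, against the clock's 58.2%, and holds 0.00281 mM of ended chains. The turning of growing radical and radical scavenger into ended chains and the length of the run, against one ten times as long, together account for part of eta's empty result: with that step removed eta gives 6.71%, and left for 80.0 h it gives 33.8%. A repeat of epsilon at 10 °C has a clock of 0.575 h, shorter than the run, and it ends with 0% of its scavenger and 33.8% of monomer in chains.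

The numbers in the tables were generated by integration with made-up constants.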